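**Retrosynthetic overview**
1. The butenolide is attached last: C12–C13 by 9-BBN hydroboration / B-alkyl Suzuki coupling of a C9-vinyl diene with 4-bromofuran-2(5H)-one.
2. 5α-H and 6α-OH come from α-face hydroboration of a Δ5,Δ8-diene (ring B as a 1,4-cyclohexadiene).
3. The decalin comes from an acyclic 1,7-enyne in one flask: ring-closing enyne metathesis closes ring A (C5=C10), then a Diels–Alder reaction with but-2-ynal closes ring B (C7–C8 and C9–C10) and gives the Δ8 alkene directly.
4. The enyne comes from trans-selective α-ethynylation of an α-methyl-γ-butyrolactone (quaternary C4); the lactone comes from (R)-epichlorohydrin (C2), isopropenyl Grignard and propionic acid.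
5. Ring order: A, then B in the same operation; the butenolide ring is brought in intact.

Assumption: labdane numbering (C1–C20) is used for positions; 6 and 7 are mixtures of epimers at the propionate-derived methine carbon, which becomes uniform in step 3.

**Step 1**
Reactants: 1 (R)-epichlorohydrin; 2 isopropenylmagnesium bromide
Product: 4 (2R)-2-(2-methylprop-2-en-1-yl)oxirane, via chlorohydrin 3 (not isolated)
Conditions: CuI (10 mol %), THF, −40 °C; then aq. NaOH, rt
Reagents that add atoms: isopropenylmagnesium bromide 2, C=C(C)[Mg]Br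
Why: Cu-catalysed Grignard opening at the epoxide CH2 of epichlorohydrin, then base-induced closure of the chlorohydrin (intramolecular Williamson reaction); no bond to the stereocentre is broken, so the centre of 1 becomes C2.

**Step 2**
Reactants: 4 (2R)-2-(2-methylprop-2-en-1-yl)oxirane; 5 propionic acid
Product: 7 (5S)-3-methyl-5-(2-methylprop-2-en-1-yl)oxolan-2-one (3-epimers), via hydroxy acid 6 (not isolated)
Conditions: 5, LDA (2.1 equiv), THF/HMPA, 0 → 50 °C; then 4; aq. HCl; TsOH (cat.), toluene, 80 °C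
Reagents that add atoms: propionic acid 5, CCC(=O)O
Why: Opening of the terminal epoxide by the carboxylic acid dianion (Creger reaction), then acid-catalysed γ-lactonisation; C2 is untouched and the new methine centre is erased in step 3.

**Step 3**
Reactants: 7 lactone; 8 TMS-EBX, 1-[(trimethylsilyl)ethynyl]-1,2-benziodoxol-3(1H)-one
Product: 10 (3S,5R)-3-ethynyl-3-methyl-5-(2-methylprop-2-en-1-yl)oxolan-2-one, via silylalkyne 9 (not isolated)
Conditions: LDA (1.1 equiv), THF, −78 °C; 8, −78 → −20 °C; then TBAF (wet THF), 0 °C; aq. NH4Cl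
Reagents that add atoms: TMS-EBX 8, C[Si](C)(C)C#CI1OC(=O)c2ccccc12
Why: Electrophilic α-alkynylation of the lactone enolate with a hypervalent-iodine EBX reagent (Waser alkynylation), then desilylation; the planar enolate is attacked anti to the γ-substituent, as in alkylations of γ-substituted butyrolactones, so quaternary C4 forms with ethynyl (C5) trans to C1 (about 10:1 expected).

**Step 4**
Reactants: 10 ethynyl lactone
Product: 11 (2S,4R)-2-ethynyl-2,6-dimethylhept-6-ene-1,4-diol
Conditions: LiAlH4, THF, 0 °C; Fieser work-up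
Reagents that add atoms: none
Why: Hydride reduction of the lactone to the diol (C19–OH and C2–OH); alkyne, alkene and both stereocentres are untouched.

**Step 5**
Reactants: 11 diol
Product: 12 (2S,4R)-1,4-bis(tert-butyldimethylsilyloxy)-2-ethynyl-2,6-dimethylhept-6-ene
Conditions: TBSOTf (2.5 equiv), 2,6-lutidine, CH2Cl2, −78 → 0 °C
Reagents that add atoms: tert-butyldimethylsilyl triflate, CC(C)(C)[Si](C)(C)OS(=O)(=O)C(F)(F)F
Why: Silyl ether formation on the primary neopentyl and the secondary alcohol, so that the Ru catalyst, Lewis acid, borane and ylide used later meet no free OH at C2 or C19.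

**Step 6**
Reactants: 12 bis-TBS enyne; 13 but-2-ynal
Product: 15 2α,19-bis(tert-butyldimethylsilyloxy)-12,13,14,15,16-pentanorlabda-5,8-dien-11-al, via diene 14 (not isolated)
Conditions: Stewart–Grubbs catalyst (10 mol %), ethylene (1 atm), toluene, 80 °C; then 13 (2 equiv), Me2AlCl (25 mol %), −40 → 0 °C, same flask
Reagents that add atoms: but-2-ynal 13, CC#CC=O
Why: Ring-closing enyne metathesis (yne-then-ene, helped by the gem-disubstituted C4) gives the 1-vinyl-2-methylcyclohexene 14, and its Lewis-acid-promoted Diels–Alder reaction with the ynal closes ring B; the free diene terminus C7 bonds to the ynal β-carbon (ortho regiochemistry), and the dienophile adds anti to the pseudoaxial C4–CH2OTBS group, which sets quaternary C10 with its methyl cis to C19.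

**Step 7**
Reactants: 15 dienal
Product: 17 2α,19-bis(tert-butyldimethylsilyloxy)-12,13,14,15,16-pentanorlabd-8-ene-6α,11-diol, via organoborane 16 (not isolated)
Conditions: BH3·THF (3 equiv), THF, 0 °C → rt; then aq. NaOH, H2O2, 0 °C
Reagents that add atoms: hydrogen peroxide, OO
Why: Hydroboration–oxidation (the aldehyde is reduced at the same time): B adds to C6 and H to C5 of the trisubstituted Δ5 alkene, syn from the α face because the β face is blocked by the axial C10-methyl and C4–CH2OTBS (as in Δ5-steroids); this sets 5α-H (trans-decalin) and 6α-OH, and the tetrasubstituted Δ8 alkene does not react.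

**Step 8**
Reactants: 17 diol
Product: 18 2α,19-bis(tert-butyldimethylsilyloxy)-6α-hydroxy-12,13,14,15,16-pentanorlabd-8-en-11-al
Conditions: MnO2 (15 equiv), CH2Cl2, rt
Reagents that add atoms: none
Why: Chemoselective MnO2 oxidation of the allylic primary alcohol; the secondary, non-allylic 6-OH is not oxidised.

**Step 9**
Reactants: 18 enal; 19 methyltriphenylphosphonium bromide
Product: 20 2α,19-bis(tert-butyldimethylsilyloxy)-13,14,15,16-tetranorlabda-8,11-dien-6α-ol
Conditions: 19 (3 equiv), KHMDS (2.8 equiv), THF, 0 °C; then 18, 0 °C → rt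
Reagents that add atoms: methyltriphenylphosphonium bromide 19, C[P+](c1ccccc1)(c1ccccc1)c1ccccc1.[Br-]
Why: Wittig methylenation of the hindered enal (as for β-cyclocitral) gives the C9-vinyl diene; no stereocentre is involved.

**Step 10**
Reactants: 20 vinyl diene; 21 4-bromofuran-2(5H)-one
Product: 23 2α,19-bis(tert-butyldimethylsilyloxy)-6α-hydroxylabda-8,13-dien-15,16-olide, via alkylborane 22 (not isolated)
Conditions: 9-BBN (2.5 equiv), THF, 0 °C → rt; then 21, Pd(dppf)Cl2 (5 mol %), AsPh3 (10 mol %), aq. K3PO4, DMF, rt → 40 °C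
Reagents that add atoms: 4-bromofuran-2(5H)-one 21, BrC1=CC(=O)OC1
Why: Anti-Markovnikov hydroboration of the only monosubstituted alkene by 9-BBN, then B-alkyl Suzuki–Miyaura coupling of the primary alkylborane with the β-bromobutenolide, forms C12–C13; the tetrasubstituted alkene and all stereocentres are untouched.

**Step 11**
Reactants: 23 bis-TBS butenolide
Product: 24 2α,6α,19-trihydroxylabda-8,13-dien-15,16-olide (2R,4S,5R,6S,10S), the target
Conditions: HF·pyridine, THF/pyridine, 0 °C → rt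
Reagents that add atoms: none
Why: Fluoride cleavage of both silyl ethers under non-basic conditions that leave the butenolide and the homoallylic alcohol intact.

**Compound list**
1 | (R)-epichlorohydrin | ClC[C@H]1CO1 | starting material
2 | isopropenylmagnesium bromide | C=C(C)[Mg]Br | starting material
3 | (2R)-1-chloro-4-methylpent-4-en-2-ol | C=C(C)C[C@@H](O)CCl | intermediate
4 | (2R)-2-(2-methylprop-2-en-1-yl)oxirane | C=C(C)C[C@@H]1CO1 | intermediate
5 | propionic acid | CCC(=O)O | starting material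
6 | (4S)-4-hydroxy-2,6-dimethylhept-6-enoic acid (2-epimers) | C=C(C)C[C@@H](O)CC(C)C(=O)O | intermediate
7 | (5S)-3-methyl-5-(2-methylprop-2-en-1-yl)oxolan-2-one (3-epimers) | C=C(C)C[C@@H]1CC(C)C(=O)O1 | intermediate
8 | TMS-EBX, 1-[(trimethylsilyl)ethynyl]-1,2-benziodoxol-3(1H)-one | C[Si](C)(C)C#CI1OC(=O)c2ccccc12 | starting material
9 | (3S,5R)-3-methyl-5-(2-methylprop-2-en-1-yl)-3-[(trimethylsilyl)ethynyl]oxolan-2-one | C=C(C)C[C@@H]1C[C@@](C)(C#C[Si](C)(C)C)C(=O)O1 | intermediate
10 | (3S,5R)-3-ethynyl-3-methyl-5-(2-methylprop-2-en-1-yl)oxolan-2-one | C=C(C)C[C@@H]1C[C@@](C)(C#C)C(=O)O1 | intermediate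
11 | (2S,4R)-2-ethynyl-2,6-dimethylhept-6-ene-1,4-diol | C=C(C)C[C@@H](O)C[C@@](C)(C#C)CO | intermediate
12 | (2S,4R)-1,4-bis(tert-butyldimethylsilyloxy)-2-ethynyl-2,6-dimethylhept-6-ene | C=C(C)C[C@@H](O[Si](C)(C)C(C)(C)C)C[C@@](C)(C#C)CO[Si](C)(C)C(C)(C)C | intermediate
13 | but-2-ynal | CC#CC=O | starting material
14 | (4R,6S)-4-(tert-butyldimethylsilyloxy)-6-[(tert-butyldimethylsilyloxy)methyl]-1-ethenyl-2,6-dimethylcyclohex-1-ene | C=CC1=C(C)C[C@@H](O[Si](C)(C)C(C)(C)C)C[C@]1(C)CO[Si](C)(C)C(C)(C)C | intermediate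
15 | 2α,19-bis(TBS-oxy)-12,13,14,15,16-pentanorlabda-5,8-dien-11-al (4β-CH2OTBS, 10β-CH3) | CC1=C(C=O)[C@@]2(C)C[C@@H](O[Si](C)(C)C(C)(C)C)C[C@](C)(CO[Si](C)(C)C(C)(C)C)C2=CC1 | intermediate
16 | 6α-boryl 11-O-boryl adduct of 15 (5α-H) | CC1=C(COB)[C@@]2(C)C[C@@H](O[Si](C)(C)C(C)(C)C)C[C@](C)(CO[Si](C)(C)C(C)(C)C)[C@@H]2[C@@H](B)C1 | intermediate
17 | 2α,19-bis(TBS-oxy)-12,13,14,15,16-pentanorlabd-8-ene-6α,11-diol | CC1=C(CO)[C@@]2(C)C[C@@H](O[Si](C)(C)C(C)(C)C)C[C@](C)(CO[Si](C)(C)C(C)(C)C)[C@@H]2[C@@H](O)C1 | intermediate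
18 | 2α,19-bis(TBS-oxy)-6α-hydroxy-12,13,14,15,16-pentanorlabd-8-en-11-al | CC1=C(C=O)[C@@]2(C)C[C@@H](O[Si](C)(C)C(C)(C)C)C[C@](C)(CO[Si](C)(C)C(C)(C)C)[C@@H]2[C@@H](O)C1 | intermediate
19 | methyltriphenylphosphonium bromide | C[P+](c1ccccc1)(c1ccccc1)c1ccccc1.[Br-] | starting material
20 | 2α,19-bis(TBS-oxy)-13,14,15,16-tetranorlabda-8,11-dien-6α-ol | CC1=C(C=C)[C@@]2(C)C[C@@H](O[Si](C)(C)C(C)(C)C)C[C@](C)(CO[Si](C)(C)C(C)(C)C)[C@@H]2[C@@H](O)C1 | intermediate
21 | 4-bromofuran-2(5H)-one | BrC1=CC(=O)OC1 | starting material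
22 | 12-(9-borabicyclo[3.3.1]nonan-9-yl) adduct of 20 (6-O-borinate) | CC1=C(CCB2C3CCCC2CCC3)[C@@]2(C)C[C@@H](O[Si](C)(C)C(C)(C)C)C[C@](C)(CO[Si](C)(C)C(C)(C)C)[C@@H]2[C@@H](OB2C3CCCC2CCC3)C1 | intermediate
23 | 2α,19-bis(TBS-oxy)-6α-hydroxylabda-8,13-dien-15,16-olide | CC1=C(CCC2=CC(=O)OC2)[C@@]2(C)C[C@@H](O[Si](C)(C)C(C)(C)C)C[C@](C)(CO[Si](C)(C)C(C)(C)C)[C@@H]2[C@@H](O)C1 | intermediate
24 | 2α,6α,19-trihydroxylabda-8,13-dien-15,16-olide (2R,4S,5R,6S,10S) | CC1=C(CCC2=CC(=O)OC2)[C@@]2(C)C[C@@H](O)C[C@](C)(CO)[C@@H]2[C@@H](O)C1 | target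

**Totals**
Total step count: 11. Longest linear sequence: 11 steps (from 1).

**Three steps most likely to fail**

Step 6. The metathesis must form a tetrasubstituted ring alkene next to a quaternary propargylic carbon, and the cycloaddition must pick one diene face. The fallback sets out from 12 and comes back at 14, which is then isolated and taken to 15 with 13 and Me2AlCl in a separate operation. Ring A is closed by an aldol condensation instead of metathesis. Ozonolysis of the 1,1-disubstituted alkene of 12 (O3, CH2Cl2, −78 °C; Me2S; the alkyne survives) gives the methyl ketone F1. Anti-Markovnikov hydration of the alkyne (dicyclohexylborane, then NaBO3) gives the keto aldehyde F2. Pyrrolidinium acetate (benzene, 60 °C) condenses the aldehyde α-carbon onto the ketone through its enamine to give the cyclohexenecarbaldehyde F3. Wittig methylenation (Ph3P=CH2) gives 14.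

Step 3. EBX alkynylation of a simple, non-stabilised lactone enolate has little precedent. The fallback sets out from 7 and comes back at 11. Kende-type dichlorovinylation of the enolate (LDA, trichloroethylene, THF/HMPA) gives the dichlorovinyl lactone F4 with the same trans selectivity. LiAlH4 reduces it to the dichlorovinyl diol F5. Excess n-BuLi (−78 → 0 °C) eliminates both chlorides to the acetylide, which gives 11 on protonation.

Step 10. The B-alkyl Suzuki coupling runs with a base-sensitive bromobutenolide and a free 6-OH. The fallback sets out from 20 and comes back at 23. Hydroboration with 9-BBN and oxidation (NaBO3) gives the primary alcohol F6. Selective Appel iodination of the primary alcohol (I2, PPh3, imidazole, 0 °C) gives the iodide F7. Nickel-catalysed reductive cross-electrophile coupling of F7 with 21 (NiI2·glyme, dtbbpy, Zn, DMA) gives 23.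

**Further compounds**
F1 | step 6 | (4S,6S)-4-(tert-butyldimethylsilyloxy)-6-[(tert-butyldimethylsilyloxy)methyl]-6-methyloct-7-yn-2-one | CC(=O)C[C@@H](O[Si](C)(C)C(C)(C)C)C[C@@](C)(C#C)CO[Si](C)(C)C(C)(C)C
F2 | step 6 | (3S,5S)-5-(tert-butyldimethylsilyloxy)-3-[(tert-butyldimethylsilyloxy)methyl]-3-methyl-7-oxooctanal | CC(=O)C[C@@H](O[Si](C)(C)C(C)(C)C)C[C@@](C)(CC=O)CO[Si](C)(C)C(C)(C)C
F3 | step 6 | (4R,6S)-4-(tert-butyldimethylsilyloxy)-6-[(tert-butyldimethylsilyloxy)methyl]-2,6-dimethylcyclohex-1-ene-1-carbaldehyde | O=CC1=C(C)C[C@@H](O[Si](C)(C)C(C)(C)C)C[C@]1(C)CO[Si](C)(C)C(C)(C)C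
F4 | step 3 | (3R,5R)-3-[(E)-1,2-dichloroethenyl]-3-methyl-5-(2-methylprop-2-en-1-yl)oxolan-2-one | C=C(C)C[C@@H]1C[C@@](C)(/C(Cl)=C\Cl)C(=O)O1
F5 | step 3 | (2R,4R)-2-[(E)-1,2-dichloroethenyl]-2,6-dimethylhept-6-ene-1,4-diol | C=C(C)C[C@@H](O)C[C@@](C)(/C(Cl)=C\Cl)CO
F6 | step 10 | 2α,19-bis(TBS-oxy)-13,14,15,16-tetranorlabd-8-ene-6α,12-diol | CC1=C(CCO)[C@@]2(C)C[C@@H](O[Si](C)(C)C(C)(C)C)C[C@](C)(CO[Si](C)(C)C(C)(C)C)[C@@H]2[C@@H](O)C1
F7 | step 10 | 2α,19-bis(TBS-oxy)-12-iodo-13,14,15,16-tetranorlabd-8-en-6α-ol | CC1=C(CCI)[C@@]2(C)C[C@@H](O[Si](C)(C)C(C)(C)C)C[C@](C)(CO[Si](C)(C)C(C)(C)C)[C@@H]2[C@@H](O)C1
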